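## Retrosynthetic overview

1. Numbering used below: the seven-membered ring is C1 (CH–O-angeloyl beside the ring-fusion CH), C2 (CH2), C3 (CMe=), C4 (=CH), C5 (CH–O-angeloyl), C6 (quaternary CMe), C10 (ring-fusion CH); the five-membered ring is C6, C7 (CHOH), C8 (CH2), C9 (C(OH)iPr), C10.
2. Enabling feature: in the five-membered ring the oxygenated C7 lies between quaternary C6 and methylene C8, which is a masked 2-oxyallyl cation whose C6 terminus carries the vicinal C5 oxygen and can be stored as an epoxide. It faces the oxygenated C9 next to C10, the two carbons of an isopropyl ketone enol ether whose oxygen is 1,3 to the C1 oxygen and can be tied to it in a temporary six-membered silylene ring.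
3. Disconnections, last to first: C7–OH from the ketone; the two angelates; C3=C4 by ring-closing metathesis (seven-membered ring, formed second); C6–C10 and C8–C9 together by a (3+2) annulation of an epoxy enolsilane (C4–C8) with a cyclic silyl enol ether (C9, C10, C1–C3) (five-membered ring, formed first).
4. Fragments: the enol ether comes from (R)-epichlorohydrin by dithiane alkylation, cuprate opening and silylene ring formation; the epoxy enolsilane comes from acrolein by Still–Gennari olefination, Sharpless epoxidation and methyl ketone formation. These are the only sources of absolute configuration.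
5. The ketone created at C7 by the annulation stands in for the C7 hydroxyl until both esters are in place, and the silylene ring is cleaved after the seven-membered ring is closed.

Key step: step 13

Remark: the esters are taken as (Z)-2-methylbut-2-enoates (angelates) as drawn; intermediates 21–24 are named by constitution and their configuration is given by the SMILES (identical to 25 at the shared centres).

## Route

Step 1
Reactants: 1 2-methylpropanal; 2 propane-1,3-dithiol
Product: 3 2-(propan-2-yl)-1,3-dithiane
Conditions: BF3·OEt2 (cat.), CH2Cl2, 0 °C to rt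
Reagents that add atoms: none
Why: Lewis-acid thioacetalisation of the aldehyde gives the dithiane that will act as the acyl anion equivalent (Corey–Seebach umpolung) for the isopropyl ketone carbon C9.

Step 2
Reactants: 3 2-(propan-2-yl)-1,3-dithiane; 4 (R)-epichlorohydrin
Product: 7 2-{[(2R)-oxiran-2-yl]methyl}-2-(propan-2-yl)-1,3-dithiane, via 2-lithio-2-(propan-2-yl)-1,3-dithiane 5 (not isolated), via lithium chlorohydrin alkoxide 6 (not isolated)
Conditions: n-BuLi, THF, −25 °C; then 4, −78 °C to rt
Reagents that add atoms: none
Why: Corey–Seebach alkylation, in which the lithiated dithiane opens the epoxide of 4 at its CH2 terminus and the resulting alkoxide displaces chloride to form the new epoxide, so that the C–O bond of the stereocentre is never broken and (R)-4 should give (R)-7.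

Step 3
Reactants: 7 2-{[(2R)-oxiran-2-yl]methyl}-2-(propan-2-yl)-1,3-dithiane
Product: 8 (2S)-4-methyl-1-[2-(propan-2-yl)-1,3-dithian-2-yl]pent-4-en-2-ol
Conditions: isopropenylmagnesium bromide, CuI (10 mol%), THF, −40 to 0 °C
Reagents that add atoms: isopropenylmagnesium bromide, C=C(C)[Mg]Br
Why: copper-catalysed Grignard opening of a terminal epoxide occurs at the unsubstituted carbon, which installs the 2-methylallyl group (C2, C3 and its methyl) and leaves the carbinol centre (future C1, S) untouched.

Step 4
Reactants: 8 (2S)-4-methyl-1-[2-(propan-2-yl)-1,3-dithian-2-yl]pent-4-en-2-ol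
Product: 9 (5S)-5-hydroxy-2,7-dimethyloct-7-en-3-one
Conditions: MeI, CaCO3, MeCN/H2O (9:1), 45 °C
Reagents that add atoms: water, O
Why: S-methylation followed by hydrolysis (alkylative dithiane cleavage) unmasks the ketone under buffered conditions that should spare the β-hydroxy ketone and the alkene.

Step 5
Reactants: 9 (5S)-5-hydroxy-2,7-dimethyloct-7-en-3-one
Product: 10 (4S)-2,2-di-tert-butyl-4-(2-methylprop-2-en-1-yl)-6-(propan-2-yl)-4H-1,3,2-dioxasiline
Conditions: t-Bu2Si(OTf)2 (1.1 equiv), Et3N (3 equiv), CH2Cl2, −78 °C to rt
Reagents that add atoms: di-tert-butylsilyl bis(trifluoromethanesulfonate), CC(C)(C)[Si](OS(=O)(=O)C(F)(F)F)(OS(=O)(=O)C(F)(F)F)C(C)(C)C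
Why: silyl triflate and amine convert a ketone into its silyl enol ether (soft enolisation), and here the hydroxyl is silylated first so that the second Si–O bond forms intramolecularly and the proton is lost from the C10 methylene inside the forming six-membered ring, which gives the endocyclic enol ether with C1 and the enol oxygen necessarily cis; this ring is temporary and is removed in step 15.

Step 6
Reactants: 11 acrolein; 12 ethyl 2-[bis(2,2,2-trifluoroethoxy)phosphoryl]propanoate
Product: 13 ethyl (2Z)-2-methylpenta-2,4-dienoate
Conditions: KN(SiMe3)2, 18-crown-6, THF, −78 °C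
Reagents that add atoms: none
Why: Still–Gennari olefination, in which the electron-poor trifluoroethyl phosphonate makes elimination faster than equilibration and so delivers the Z trisubstituted enoate with the ester carbon cis to the vinyl group.

Step 7
Reactants: 13 ethyl (2Z)-2-methylpenta-2,4-dienoate
Product: 14 (2Z)-2-methylpenta-2,4-dien-1-ol
Conditions: i-Bu2AlH (2.2 equiv), CH2Cl2, −78 °C
Reagents that add atoms: none
Why: hydride reduction of an α,β-unsaturated ester with the aluminium hydride at low temperature stops at the allylic alcohol and does not change the alkene geometry.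

Step 8
Reactants: 14 (2Z)-2-methylpenta-2,4-dien-1-ol
Product: 15 [(2S,3R)-3-ethenyl-2-methyloxiran-2-yl]methanol
Conditions: Ti(OiPr)4 (10 mol%), L-(+)-diethyl tartrate (12 mol%), t-BuOOH, 4 Å molecular sieves, CH2Cl2, −20 °C
Reagents that add atoms: tert-butyl hydroperoxide, CC(C)(C)OO
Why: Sharpless asymmetric epoxidation is hydroxyl-directed, so only the allylic trisubstituted double bond of the dienol is oxidised, and with L-(+)-tartrate the oxygen is delivered to the face that gives the (2S,3R) epoxy alcohol, which fixes C5 and the epoxide carbon that becomes C6, with the vinyl group cis to the hydroxymethyl group as in the Z alkene.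

Step 9
Reactants: 15 [(2S,3R)-3-ethenyl-2-methyloxiran-2-yl]methanol
Product: 16 (2R,3R)-3-ethenyl-2-methyloxirane-2-carbaldehyde
Conditions: Dess–Martin periodinane, pyridine, CH2Cl2, 0 °C
Reagents that add atoms: none
Why: Dess–Martin oxidation of the primary alcohol under buffered conditions gives the aldehyde, whose α-carbon is quaternary and cannot epimerise.

Step 10
Reactants: 16 (2R,3R)-3-ethenyl-2-methyloxirane-2-carbaldehyde
Product: 17 1-[(2S,3R)-3-ethenyl-2-methyloxiran-2-yl]ethan-1-ol (both carbinol epimers)
Conditions: MeMgBr, THF, −78 °C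
Reagents that add atoms: methylmagnesium bromide, C[Mg]Br
Why: Grignard addition to the aldehyde is much faster than attack on the vinyl epoxide at low temperature, and the new carbinol centre need not be controlled because it is oxidised in the next step.

Step 11
Reactants: 17 1-[(2S,3R)-3-ethenyl-2-methyloxiran-2-yl]ethan-1-ol
Product: 18 1-[(2R,3R)-3-ethenyl-2-methyloxiran-2-yl]ethan-1-one
Conditions: Dess–Martin periodinane, pyridine, CH2Cl2, 0 °C to rt
Reagents that add atoms: none
Why: Dess–Martin oxidation of the secondary alcohol gives the methyl ketone without acid or base that could open the vinyl epoxide.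

Step 12
Reactants: 18 1-[(2R,3R)-3-ethenyl-2-methyloxiran-2-yl]ethan-1-one
Product: 20 triethyl({1-[(2R,3R)-3-ethenyl-2-methyloxiran-2-yl]ethenyl}oxy)silane, via lithium enolate 19 (not isolated)
Conditions: LiN(SiMe3)2, THF, −78 °C; then Et3SiCl, Et3N, −78 to 0 °C
Reagents that add atoms: chlorotriethylsilane, CC[Si](Cl)(CC)CC
Why: kinetic deprotonation can only occur at the methyl group because the other α-carbon is the quaternary epoxide carbon, and O-silylation of the lithium enolate gives the epoxy enolsilane (silyl enol ether formation).

Step 13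
Reactants: 10 (4S)-2,2-di-tert-butyl-4-(2-methylprop-2-en-1-yl)-6-(propan-2-yl)-4H-1,3,2-dioxasiline; 20 triethyl({1-[(2R,3R)-3-ethenyl-2-methyloxiran-2-yl]ethenyl}oxy)silane
Product: 21 silylene-bridged cyclopentanone (C7 ketone; C1–O and C9–O bridged by t-Bu2Si; C5–OSiEt3; ethenyl on C5; 2-methylprop-2-enyl on C1; C1, C5, C6, C9 and C10 configured as in 25)
Conditions: Et3SiOTf (10 mol%), 2,6-di-tert-butyl-4-methylpyridine (10 mol%), CH2Cl2, −78 °C, 20 added over 2 h to 10 (1.3 equiv), then −40 °C
Reagents that add atoms: none
Why: Proposed new method: Et3SiOTf silylates the epoxide oxygen of 20, the enol silane π system assists heterolysis of the tertiary C6–O bond to a 2-siloxyallyl cation held as a tight ion pair, the nucleophilic C10 of 10 attacks C6 from the side opposite the leaving oxygen, the resulting cyclic silyloxocarbenium ion at C9 is captured by the enol silane carbon C8 (intramolecular Mukaiyama aldol) and the Et3Si group on the C7 carbonyl oxygen is handed to the next epoxide, so that the catalyst turns over and the net reaction is an isomerising addition of 10 to 20. The closest known reaction types are the silyl-triflate-catalysed (4+3) cycloaddition of epoxy enolsilanes with dienes, which is stereospecific with inversion at the epoxide carbon, and the Lewis-acid (3+2) cyclopentanone annulation of 2-siloxyallyl cations with enol silyl ethers, and their combination at a tertiary epoxide carbon is untested. The only ring closed is the cyclopentanone: the C6–C10 bond forms between the two fragments and the C8–C9 bond then closes the five-membered ring in a 5-(enolendo)-exo-trig mode onto the oxocarbenium carbon. C6 is set by inversion of the (2R) epoxide carbon while C5 is carried through unchanged, C10 is set by attack on the dioxasiline face anti to the 2-methylallyl group at C1, and C9 is set by the obligatory cis fusion of the new cyclopentane to the six-membered silylene ring, which places isopropyl cis to H-10; this pairing of enantiomers should be the matched one, because the backside trajectory at C6 lets the methyl group occupy the crowded sector between C9 and C1 while the C5 substituent points away from the silylene ring. The step needs cross reaction over self-condensation of 20, C6–O over allylic C5–O ionisation and C- over O-closure at C9, and these should be secured by slow addition of 20 to an excess of the more nucleophilic 10, by the siloxyallyl stabilisation that is available only at C6, and by the reversibility of ketal formation under the silyl triflate.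

Step 14
Reactants: 21 silylene-bridged cyclopentanone
Product: 22 tricyclic silylene ketone (hexahydroazulenone core of 25 with C7 ketone, C5–OSiEt3, and C1–O and C9–O bridged by t-Bu2Si)
Conditions: second-generation Grubbs catalyst RuCl2(=CHPh)(PCy3)(H2IMes) (10 mol%), toluene (0.005 M), 80 °C
Reagents that add atoms: none
Why: ring-closing metathesis with the ruthenium carbene should load on the vinyl group and close onto the 1,1-disubstituted alkene to form the trisubstituted C3=C4 bond, the two chains being trans on adjacent ring carbons (one of them held pseudoequatorial by the silylene ring) so that the trans-fused seven-membered ring can close, while ketone and silyl ethers are inert.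

Step 15
Reactants: 22 tricyclic silylene ketone
Product: 23 3,4,8-trihydroxy-6,8a-dimethyl-3-(propan-2-yl)-3,3a,4,5,8,8a-hexahydroazulen-1(2H)-one (free hydroxyls at C1, C5 and C9; ketone at C7)
Conditions: HF·pyridine, pyridine, THF, 0 °C to rt
Reagents that add atoms: none
Why: fluoride-driven desilylation under weakly acidic, buffered conditions cleaves the triethylsilyl ether and the temporary di-tert-butylsilylene ring without the base that would trigger retro-aldol cleavage or dehydration of the β-hydroxy ketone units.

Step 16
Reactants: 23 triol ketone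
Product: 24 3-hydroxy-6,8a-dimethyl-1-oxo-3-(propan-2-yl)-1,2,3,3a,4,5,8,8a-octahydroazulene-4,8-diyl bis[(2Z)-2-methylbut-2-enoate] (diangelate ketone)
Conditions: angelic acid (5 equiv), 2,4,6-trichlorobenzoyl chloride, Et3N, toluene, rt; then 23, 70 °C
Reagents that add atoms: angelic acid [(2Z)-2-methylbut-2-enoic acid], C/C=C(/C)C(O)=O
Why: Yamaguchi esterification through the mixed anhydride of angelic acid acylates the two secondary hydroxyls at C1 and C5 while the tertiary C9 hydroxyl stays free and C7 is still a carbonyl, and leaving out 4-(dimethylamino)pyridine avoids the conjugate addition that isomerises angelate to tiglate.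

Step 17
Reactants: 24 diangelate ketone
Product: 25 target, 1,3-dihydroxy-6,8a-dimethyl-3-(propan-2-yl)-1,2,3,3a,4,5,8,8a-octahydroazulene-4,8-diyl bis[(2Z)-2-methylbut-2-enoate], (1S,5R,6R,7R,9R,10S) in the numbering of the overview
Conditions: NaBH4, CeCl3·7H2O, MeOH, −78 to −40 °C
Reagents that add atoms: none
Why: Luche-type hydride reduction should occur from the face of the C7 carbonyl opposite the angular methyl group on C6 and the pseudoaxial hydroxyl on C9, as in the reduction of 17-keto steroids, which places the new hydroxyl cis to both and gives the 7R carbinol, and the conjugated esters are not reduced at this temperature.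

## Compound list

1 | 2-methylpropanal | CC(C)C=O | starting material
2 | propane-1,3-dithiol | SCCCS | starting material
3 | 2-(propan-2-yl)-1,3-dithiane | CC(C)C1SCCCS1 | intermediate
4 | (R)-epichlorohydrin, (2R)-2-(chloromethyl)oxirane | ClC[C@H]1CO1 | starting material
5 | 2-lithio-2-(propan-2-yl)-1,3-dithiane (not isolated) | [Li]C1(C(C)C)SCCCS1 | intermediate
6 | lithium (2R)-1-chloro-3-[2-(propan-2-yl)-1,3-dithian-2-yl]propan-2-olate (not isolated) | ClC[C@H]([O-])CC1(C(C)C)SCCCS1.[Li+] | intermediate
7 | 2-{[(2R)-oxiran-2-yl]methyl}-2-(propan-2-yl)-1,3-dithiane | C1[C@H](O1)CC2(C(C)C)SCCCS2 | intermediate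
8 | (2S)-4-methyl-1-[2-(propan-2-yl)-1,3-dithian-2-yl]pent-4-en-2-ol | C=C(C)C[C@H](O)CC1(C(C)C)SCCCS1 | intermediate
9 | (5S)-5-hydroxy-2,7-dimethyloct-7-en-3-one | CC(C)C(=O)C[C@@H](O)CC(C)=C | intermediate
10 | (4S)-2,2-di-tert-butyl-4-(2-methylprop-2-en-1-yl)-6-(propan-2-yl)-4H-1,3,2-dioxasiline | CC(C)C1=C[C@H](CC(C)=C)O[Si](O1)(C(C)(C)C)C(C)(C)C | intermediate
11 | acrolein (prop-2-enal) | C=CC=O | starting material
12 | ethyl 2-[bis(2,2,2-trifluoroethoxy)phosphoryl]propanoate | CCOC(=O)C(C)P(=O)(OCC(F)(F)F)OCC(F)(F)F | starting material
13 | ethyl (2Z)-2-methylpenta-2,4-dienoate | C=C/C=C(/C)C(=O)OCC | intermediate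
14 | (2Z)-2-methylpenta-2,4-dien-1-ol | C=C/C=C(/C)CO | intermediate
15 | [(2S,3R)-3-ethenyl-2-methyloxiran-2-yl]methanol | C=C[C@H]1O[C@@]1(C)CO | intermediate
16 | (2R,3R)-3-ethenyl-2-methyloxirane-2-carbaldehyde | C=C[C@H]1O[C@@]1(C)C=O | intermediate
17 | 1-[(2S,3R)-3-ethenyl-2-methyloxiran-2-yl]ethan-1-ol (carbinol epimers) | C=C[C@H]1O[C@@]1(C)C(C)O | intermediate
18 | 1-[(2R,3R)-3-ethenyl-2-methyloxiran-2-yl]ethan-1-one | C=C[C@H]1O[C@@]1(C)C(C)=O | intermediate
19 | lithium 1-[(2R,3R)-3-ethenyl-2-methyloxiran-2-yl]ethen-1-olate (not isolated) | C=C[C@H]1O[C@@]1(C)C(=C)[O-].[Li+] | intermediate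
20 | triethyl({1-[(2R,3R)-3-ethenyl-2-methyloxiran-2-yl]ethenyl}oxy)silane | C=C[C@H]1O[C@@]1(C)C(=C)O[Si](CC)(CC)CC | intermediate
21 | 2,2-di-tert-butyl-5-methyl-4-(2-methylprop-2-en-1-yl)-7a-(propan-2-yl)-5-[1-(triethylsilyloxy)prop-2-en-1-yl]hexahydrocyclopenta[d][1,3,2]dioxasilin-6-one, configured as in 25 | C=C[C@@H](O[Si](CC)(CC)CC)[C@@]1(C)C(=O)C[C@]2(C(C)C)O[Si](C(C)(C)C)(C(C)(C)C)O[C@@H](CC(C)=C)[C@H]12 | intermediate
22 | tricyclic silylene ketone (C7 ketone, C5–OSiEt3, C1–O and C9–O bridged by t-Bu2Si), configured as in 25 | CC1=C[C@@H](O[Si](CC)(CC)CC)[C@@]2(C)C(=O)C[C@]3(C(C)C)O[Si](C(C)(C)C)(C(C)(C)C)O[C@@H](C1)[C@H]23 | intermediate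
23 | 3,4,8-trihydroxy-6,8a-dimethyl-3-(propan-2-yl)-3,3a,4,5,8,8a-hexahydroazulen-1(2H)-one, configured as in 25 | O[C@H]1CC(C)=C[C@@H](O)[C@@]2(C)C(=O)C[C@@](O)(C(C)C)[C@H]12 | intermediate
24 | 3-hydroxy-6,8a-dimethyl-1-oxo-3-(propan-2-yl)-1,2,3,3a,4,5,8,8a-octahydroazulene-4,8-diyl bis[(2Z)-2-methylbut-2-enoate], configured as in 25 | C/C=C(/C)C(=O)O[C@H]1CC(C)=C[C@@H](OC(=O)/C(C)=C\C)[C@@]2(C)C(=O)C[C@@](O)(C(C)C)[C@H]12 | intermediate
25 | 1,3-dihydroxy-6,8a-dimethyl-3-(propan-2-yl)-1,2,3,3a,4,5,8,8a-octahydroazulene-4,8-diyl bis[(2Z)-2-methylbut-2-enoate], (1S,5R,6R,7R,9R,10S) in the overview numbering | C/C=C(/C)C(=O)O[C@H]1CC(C)=C[C@@H](OC(=O)/C(C)=C\C)[C@@]2(C)[C@H](O)C[C@@](O)(C(C)C)[C@H]12 | target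

## Step count and risks

Total step count: 17. Longest linear sequence: 12 steps (steps 6–17).

Steps most likely to fail:

**Step 13 (the labelled step).** The enol silane of 20 may condense with a second activated molecule of 20 faster than it meets 10. The epoxide may also ionise completely before the C–C bond forms, so that the configuration of C6 is no longer relayed by inversion. The fallback runs from 18 back to 21 and uses known reactions only.
- Reductive cleavage of the α C–O bond of the epoxy ketone with SmI2 (THF/MeOH, −90 °C) should give (4R)-4-hydroxy-3-methylhex-5-en-2-one F1.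
- Et3SiCl/NaI/Et3N in MeCN should silylate the hydroxyl and form the more substituted enol silane, (4R)-3-methyl-2,4-bis(triethylsilyloxy)hexa-2,5-diene F2.
- N-Bromosuccinimide (THF, −78 °C) should give the tertiary bromide (4R)-3-bromo-3-methyl-4-(triethylsilyloxy)hex-5-en-2-one F3.
- LiN(SiMe3)2 followed by Et3SiCl should give the 2-siloxyallyl bromide (4R)-3-bromo-3-methyl-2,4-bis(triethylsilyloxy)hexa-1,5-diene F4.
- F4 and 10 with ZnCl2 in CH2Cl2 (−78 to −20 °C) should undergo the Lewis-acid (3+2) cyclopentanone annulation of a 2-siloxyallyl halide with an enol silyl ether and give 21.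
- In this variant C6 is set by attack on the free cation anti to the vinyl group on C5 (C5–H eclipsing the cation plane) and no longer by inversion, so a lower selectivity at C6 has to be expected.

**Step 16.** Hot triethylamine may cause retro-aldol ring opening or dehydration of the two unprotected β-hydroxy ketone units, and acylation of the neopentyl C5 hydroxyl may stay incomplete. The fallback runs from 22 to 24 and esterifies in two stages, so that the forcing acylation is done while the C9 oxygen is still silylated.
- Pyridinium p-toluenesulfonate in MeOH (0 °C) should remove only the triethylsilyl group and give the C5 alcohol with silylene and ketone retained, 5-hydroxy silylene ketone F5.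
- Yamaguchi acylation with the angelic mixed anhydride (toluene, 70 °C) should give the 5-angeloyloxy silylene ketone F6.
- HF·pyridine should cleave the silylene to the 5-angeloyloxy-1,9-diol ketone F7.
- The unhindered C1 hydroxyl of F7 should then be acylated with the same mixed anhydride at room temperature to give 24.

**Step 14.** The ruthenium carbene may load slowly on the vinyl group next to the bulky silyloxy substituent and the quaternary carbon, so that dimerisation through the 2-methylallyl group or catalyst decay wins over ring closure. The fallback runs from 21 to 23 and reverses the order of metathesis and desilylation.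
- HF·pyridine on 21 should give the seco-triol ketone F8, whose free allylic hydroxyl is smaller and should accelerate metathesis at the adjacent vinyl group.
- Ring-closing metathesis of F8 (second-generation Hoveyda–Grubbs catalyst RuCl2(=CH-C6H4-2-OiPr)(H2IMes), CH2Cl2, 40 °C) should give 23 directly.

Further compounds
F1 | step 13 | (4R)-4-hydroxy-3-methylhex-5-en-2-one (C3 epimers) | CC(=O)C(C)[C@H](O)C=C
F2 | step 13 | (4R)-3-methyl-2,4-bis(triethylsilyloxy)hexa-2,5-diene (enol ether isomers) | CC(O[Si](CC)(CC)CC)=C(C)[C@H](O[Si](CC)(CC)CC)C=C
F3 | step 13 | (4R)-3-bromo-3-methyl-4-(triethylsilyloxy)hex-5-en-2-one (C3 epimers) | CC(=O)C(C)(Br)[C@H](O[Si](CC)(CC)CC)C=C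
F4 | step 13 | (4R)-3-bromo-3-methyl-2,4-bis(triethylsilyloxy)hexa-1,5-diene (C3 epimers) | C=C(O[Si](CC)(CC)CC)C(C)(Br)[C@H](O[Si](CC)(CC)CC)C=C
F5 | step 16 | 5-hydroxy silylene ketone (22 without the triethylsilyl group) | CC1=C[C@@H](O)[C@@]2(C)C(=O)C[C@]3(C(C)C)O[Si](C(C)(C)C)(C(C)(C)C)O[C@@H](C1)[C@H]23
F6 | step 16 | 5-angeloyloxy silylene ketone | CC1=C[C@@H](OC(=O)/C(C)=C\C)[C@@]2(C)C(=O)C[C@]3(C(C)C)O[Si](C(C)(C)C)(C(C)(C)C)O[C@@H](C1)[C@H]23
F7 | step 16 | 5-angeloyloxy-1,9-diol ketone | O[C@H]1CC(C)=C[C@@H](OC(=O)/C(C)=C\C)[C@@]2(C)C(=O)C[C@@](O)(C(C)C)[C@H]12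
F8 | step 14 | seco-triol ketone (21 without both silicon groups) | C=C[C@@H](O)[C@@]1(C)C(=O)C[C@@](O)(C(C)C)[C@@H]1[C@@H](O)CC(C)=C
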